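**Plan**

1. Numbering: C1 CH(OH), C2 CH2, C3 C=O, C4 CH(CH3), C5 CH2, C6 O–CH, C7 ring-fusion CH, C8 CH(O2C-i-Pr), C9 CH2, C10 C(CH3)(OH); C11, C12, C13 are the lactone α-carbon, carbonyl and exocyclic CH2.
2. Enabling feature: the vicinal cis-diol C1(H)(OH)–C10(CH3)(OH) in the ten-membered carbocycle is the pinacol retron of a C1 aldehyde and a C10 methyl ketone, so the last skeletal cut is C1–C10, leaving an acyclic keto aldehyde on an intact γ-lactone.
3. Earlier cuts: C11=C13 (Mannich methylenation), C8–C9 (methallylboration, C10 ketone by ozonolysis), C6–C7 (Evans syn-aldol of a succinate imide, which also delivers the O–C6/C12 lactone), C2–C3 (allyl Grignard on a Weinreb amide), C4–C5 (Evans alkylation).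
4. Forward: C1–C6 aldehyde, then aldol and lactonisation (γ-lactone ring first), C8–C10 side chain, double ozonolysis, SmI2 pinacol closure of the cyclodecane (second ring), then methylenation, acylation and deprotection.
5. Stereochemistry: C4 from auxiliary-controlled alkylation; C6 and C7 from the auxiliary-controlled syn-aldol; C8 from reagent-controlled allylboration; C1 and C10 from the chelated pinacol closure under the influence of C8 and the trans-lactone.

Key step: step 13

Assumption: (+)-Ipc2BOMe denotes the borinate made from (−)-α-pinene, whose B-allyl and B-methallyl derivatives add to the Re face of an aldehyde RCHO (O > R > H); the CIP descriptor at C7 switches between S and R with the C8 oxygen substituent although the spatial arrangement stays the same.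

**Route**

Step 1
Reactants: 1 (4R)-4-benzyl-3-propanoyl-1,3-oxazolidin-2-one; 2 1-bromo-3-methylbut-2-ene (prenyl bromide)
Product: 3 (4R)-4-benzyl-3-[(2S)-2,5-dimethylhex-4-enoyl]-1,3-oxazolidin-2-one
Conditions: NaN(SiMe3)2, THF, −78 °C; then 2, −78 to −40 °C
Reagents that add atoms: none
Why: Evans asymmetric alkylation, in which the chelated Z-sodium enolate is alkylated by the allylic bromide on the face away from the benzyl group, sets C4 as S.

Step 2
Reactants: 3 alkylated imide
Product: 4 (2S)-N-methoxy-N,2,5-trimethylhex-4-enamide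
Conditions: MeNH(OMe)·HCl, AlMe3, CH2Cl2, 0 °C to rt
Reagents that add atoms: N,O-dimethylhydroxylamine hydrochloride, CNOC.Cl
Why: Weinreb transamidation with the aluminium amide cleaves the exocyclic acyl group of the imide without touching the α-stereocentre and returns the auxiliary.

Step 3
Reactants: 4 Weinreb amide; 5 allylmagnesium bromide
Product: 6 (5S)-5,8-dimethylnona-1,7-dien-4-one
Conditions: 5 (1.3 equiv), THF, −78 to −20 °C; cold 1 M HCl quench
Reagents that add atoms: none
Why: Weinreb ketone synthesis, in which the magnesium-chelated tetrahedral adduct survives until the cold quench, should deliver a single allyl group and release the β,γ-unsaturated ketone without conjugation or epimerisation at C4.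

Step 4
Reactants: 6 allyl ketone
Product: 7 2-[(2S)-5-methylhex-4-en-2-yl]-2-(prop-2-en-1-yl)-1,3-dioxolane
Conditions: Me3SiOCH2CH2OSiMe3, Me3SiOTf (5 mol %), CH2Cl2, −78 to −20 °C; pyridine quench
Reagents that add atoms: 1,2-bis(trimethylsilyloxy)ethane, C[Si](C)(C)OCCO[Si](C)(C)C
Why: Noyori ketalisation under aprotic, low-temperature silyl triflate catalysis should convert the ketone into the dioxolane without moving the β,γ-double bond into conjugation and without enolising C4.

Step 5
Reactants: 7 dioxolane diene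
Product: 8 (3S)-3-[2-(prop-2-en-1-yl)-1,3-dioxolan-2-yl]butanal
Conditions: O3 (1 equiv, Sudan Red 7B end point), CH2Cl2, −78 °C; then PPh3, −78 °C to rt
Reagents that add atoms: ozone, [O-][O+]=O
Why: Chemoselective ozonolysis relies on the electron-rich trisubstituted alkene reacting with ozone much faster than the monosubstituted allyl group, so one equivalent should cleave only the isopropylidene terminus and give the C6 aldehyde after reductive work-up.

Step 6
Reactants: 9 (4S)-4-benzyl-1,3-oxazolidin-2-one; 10 methyl 4-chloro-4-oxobutanoate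
Product: 11 methyl 4-[(4S)-4-benzyl-2-oxo-1,3-oxazolidin-3-yl]-4-oxobutanoate
Conditions: n-BuLi, THF, −78 °C; then 10, −78 to 0 °C
Reagents that add atoms: none
Why: N-acylation of the lithiated oxazolidinone by the acid chloride is the standard entry to Evans imides and leaves the methyl ester untouched.

Step 7
Reactants: 11 succinate imide; 8 aldehyde
Product: 12 methyl (3S,4R,6S)-3-{[(4S)-4-benzyl-2-oxo-1,3-oxazolidin-3-yl]carbonyl}-4-hydroxy-6-[2-(prop-2-en-1-yl)-1,3-dioxolan-2-yl]heptanoate
Conditions: 11, Bu2BOTf, i-Pr2NEt, CH2Cl2, 0 °C; then 8, −78 to 0 °C; pH 7 buffer, MeOH, H2O2, 0 °C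
Reagents that add atoms: none
Why: Evans syn-aldol reaction, in which the Z-boron enolate of the imide (the ester is not enolised) adds through a Zimmerman–Traxler chair with the auxiliary dipole opposed, sets C7 as S and C6 as R independently of the remote C4 centre.

Step 8
Reactants: 12 aldol adduct
Product: 14 (2R,3S)-5-oxo-2-{(2S)-2-[2-(prop-2-en-1-yl)-1,3-dioxolan-2-yl]propyl}oxolane-3-carboxylic acid, via hydroxy acid ester 13 (not isolated)
Conditions: LiOH, H2O2, THF/H2O, 0 °C; Na2SO3; aq. HCl to pH 3 at 0 °C, extraction; then PPTS (cat.), toluene, 50 °C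
Reagents that add atoms: hydrogen peroxide, OO
Why: Lithium hydroperoxide cleavage of the exocyclic imide carbonyl (standard Evans auxiliary removal) is run while the C6 oxygen is still a hydroxyl and not a leaving group, and the γ-hydroxy ester then lactonises under mild acid to the trans-disubstituted γ-lactone without creating or disturbing a stereocentre.

Step 9
Reactants: 14 lactone acid
Product: 16 (2R,3S)-5-oxo-2-{(2S)-2-[2-(prop-2-en-1-yl)-1,3-dioxolan-2-yl]propyl}oxolane-3-carbaldehyde, via acid chloride 15 (not isolated)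
Conditions: 1-chloro-N,N,2-trimethylprop-1-en-1-amine, CH2Cl2, 0 °C to rt; then LiAlH(Ot-Bu)3 (1.0 equiv), THF, −78 °C
Reagents that add atoms: none
Why: Neutral acid chloride formation followed by partial reduction with the hindered hydride LiAlH(Ot-Bu)3 at low temperature should stop at the aldehyde, since lactone, ketal and alkene are inert to this reagent.

Step 10
Reactants: 16 lactone aldehyde; 17 (2-methylprop-2-en-1-yl)magnesium chloride
Product: 18 (4R,5R)-4-[(1R)-1-hydroxy-3-methylbut-3-en-1-yl]-5-{(2S)-2-[2-(prop-2-en-1-yl)-1,3-dioxolan-2-yl]propyl}oxolan-2-one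
Conditions: (+)-Ipc2BOMe, 17 (slight deficit), Et2O, −78 °C to rt, magnesium salts allowed to settle; then 16, Et2O, −78 °C; pH 7 buffer, H2O2, MeOH, 0 °C to rt
Reagents that add atoms: none
Why: Brown asymmetric methallylboration, through the chair transition state of the (−)-α-pinene-derived B-methallyldiisopinocampheylborane, should deliver the methallyl group to the Re face of the aldehyde under reagent control to give the 8R carbinol, and the neutral conditions at −78 °C spare the enolisable β-acyloxy aldehyde.

Step 11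
Reactants: 18 homoallylic alcohol
Product: 19 (4S,5R)-4-[(1R)-1-{[tert-butyl(dimethyl)silyl]oxy}-3-methylbut-3-en-1-yl]-5-{(2S)-2-[2-(prop-2-en-1-yl)-1,3-dioxolan-2-yl]propyl}oxolan-2-one
Conditions: t-BuMe2SiOTf, 2,6-lutidine, CH2Cl2, −78 to 0 °C
Reagents that add atoms: tert-butyldimethylsilyl trifluoromethanesulfonate, CC(C)(C)[Si](C)(C)OS(=O)(=O)C(F)(F)F
Why: Silyl triflate silylation under hindered-base buffering caps the C8 hydroxyl quickly at low temperature, which removes the risk of translactonisation onto C12 and installs a group that tolerates ozone, SmI2 and lithium amide base.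

Step 12
Reactants: 19 silyl ether diene
Product: 20 {2-[(2S)-1-{(2R,3S)-3-[(1R)-1-{[tert-butyl(dimethyl)silyl]oxy}-3-oxobutyl]-5-oxooxolan-2-yl}propan-2-yl]-1,3-dioxolan-2-yl}acetaldehyde
Conditions: O3, CH2Cl2, −78 °C; then PPh3, −78 °C to rt; used at once
Reagents that add atoms: ozone, [O-][O+]=O
Why: Exhaustive ozonolysis with reductive work-up cleaves the allyl and the methallyl terminus, the only alkenes present, in one operation to the C1 aldehyde and the C10 methyl ketone.

Step 13
Reactants: 20 keto aldehyde
Product: 21 (1S,4S,6R,7S,8R,10R)-8-{[tert-butyl(dimethyl)silyl]oxy}-3,3-(ethane-1,2-diyldioxy)-1,10-dihydroxy-13-norgermacran-12,6-olide (ten-membered carbocycle, trans-fused γ-lactone with C11 as CH2, cis-1,10-diol)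
Conditions: SmI2 (4 equiv, 0.1 M in THF), degassed THF, 20 °C, 20 added by syringe pump to a final 0.002 M; then pH 7 buffer
Reagents that add atoms: none
Why: SmI2 transfers one electron to the aldehyde (and more slowly to the ketone) to give a samarium-bound ketyl at C1 that couples with the C10 carbonyl carbon held on the same oxophilic trivalent samarium centre, and a second electron plus protonation on work-up give the 1,10-diol, i.e. an intramolecular pinacol coupling of a keto aldehyde whose closest precedents are SmI2- and low-valent-titanium-mediated pinacol cyclisations to medium and large rings. The cyclodecane is the only ring closed and forms in a 10-exo-trig sense (C1 ketyl onto the C10 carbonyl), with slow addition at high dilution suppressing intermolecular coupling and the trans-lactone and the C3 ketal pre-folding the chain. C1 and C10 are both new, and their mutual cis relationship should be dictated by the five-membered samarium diolate chelate that forms as the bond is made, which requires the two C–O bonds to be syn. The absolute sense at C10 should follow from the C8 stereocentre, the ketone reacting in the conformer with C10=O anti to the C8–OSi bond and the silyloxy group on the outside of the forming ring, which corresponds to the 1,3-anti C8–O/C10–O relationship of the target, and C1 then follows from the chelate. The step also needs chemoselectivity for the two carbonyls over the lactone and freedom from β-elimination, which the substrate secures because SmI2 without HMPA or protic activators does not reduce γ-lactones, C3 is a ketal (no β-keto aldehyde), the lactone carries no acceptor methylene and neither ketyl has a leaving group on its α-carbon.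

Step 14
Reactants: 21 diol
Product: 22 (1S,4S,6R,7S,8R,10R)-8-{[tert-butyl(dimethyl)silyl]oxy}-3,3-(ethane-1,2-diyldioxy)-1,10-(propane-2,2-diyldioxy)-13-norgermacran-12,6-olide
Conditions: 2,2-dimethoxypropane, PPTS (cat.), CH2Cl2, rt
Reagents that add atoms: 2,2-dimethoxypropane, COC(C)(C)OC
Why: Acid-catalysed transacetalisation closes the five-membered isopropylidene acetal across the cis-disposed vicinal diol and masks both hydroxyls for the strongly basic methylenation.

Step 15
Reactants: 22 acetonide
Product: 23 the C11-(dimethylaminomethyl) derivative of 22 (either C11 epimer)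
Conditions: LiN(i-Pr)2, THF, −78 °C; then CH2=NMe2+ I−, −78 °C to rt
Reagents that add atoms: dimethylmethylideneammonium iodide, C=[N+](C)C.[I-]
Why: Mannich reaction of the lactone lithium enolate with the preformed iminium salt is the classical first half of the α-methylenation of γ-lactones, and the new C11 centre is of no consequence because it becomes sp2 in the next step.

Step 16
Reactants: 23 Mannich base
Product: 25 (1S,4S,6R,7S,8R,10R)-8-{[tert-butyl(dimethyl)silyl]oxy}-3,3-(ethane-1,2-diyldioxy)-1,10-(propane-2,2-diyldioxy)germacr-11(13)-en-12,6-olide, via ammonium iodide 24 (not isolated)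
Conditions: MeI, MeOH, rt; then aq. NaHCO3, CH2Cl2, rt
Reagents that add atoms: none
Why: N-methylation turns the amine into a trimethylammonium leaving group and mild base then effects E1cB elimination across C11–C13 to the exocyclic methylene lactone.

Step 17
Reactants: 25 silyl ether
Product: 26 (1S,4S,6R,7R,8R,10R)-3,3-(ethane-1,2-diyldioxy)-8-hydroxy-1,10-(propane-2,2-diyldioxy)germacr-11(13)-en-12,6-olide
Conditions: HF·pyridine, pyridine, THF, 0 °C to rt
Reagents that add atoms: none
Why: Fluoride-mediated desilylation under buffered, non-basic conditions frees the C8 hydroxyl without forming an alkoxide that could add to the methylene lactone or translactonise, and both acetals are stable to it.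

Step 18
Reactants: 26 alcohol
Product: 27 (1S,4S,6R,7S,8R,10R)-3,3-(ethane-1,2-diyldioxy)-8-(2-methylpropanoyloxy)-1,10-(propane-2,2-diyldioxy)germacr-11(13)-en-12,6-olide
Conditions: (i-PrCO)2O, Et3N, DMAP (cat.), CH2Cl2, 0 °C to rt
Reagents that add atoms: 2-methylpropanoic anhydride, CC(C)C(=O)OC(=O)C(C)C
Why: DMAP-catalysed acylation esterifies the only free hydroxyl, the secondary C8 alcohol, with retention at C8.

Step 19
Reactants: 27 protected ester
Product: 28 (1S,4S,6R,7S,8R,10R)-1,10-dihydroxy-8-(2-methylpropanoyloxy)-3-oxogermacr-11(13)-en-12,6-olide (CNP0180091.1)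
Conditions: 1 M aq. HCl, THF, 0 °C to rt
Reagents that add atoms: water, O
Why: Aqueous acid hydrolysis cleaves the isopropylidene acetal and the dioxolane in one operation to release the 1,10-diol and the C3 ketone, while ester, methylene lactone and all six stereocentres should be unaffected by dilute acid.

**Compound list**

1 | (4R)-4-benzyl-3-propanoyl-1,3-oxazolidin-2-one | CCC(=O)N1C(=O)OC[C@H]1Cc1ccccc1 | starting material
2 | 1-bromo-3-methylbut-2-ene | CC(C)=CCBr | starting material
3 | (4R)-4-benzyl-3-[(2S)-2,5-dimethylhex-4-enoyl]-1,3-oxazolidin-2-one | CC(C)=CC[C@H](C)C(=O)N1C(=O)OC[C@H]1Cc1ccccc1 | intermediate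
4 | (2S)-N-methoxy-N,2,5-trimethylhex-4-enamide | CC(C)=CC[C@H](C)C(=O)N(C)OC | intermediate
5 | allylmagnesium bromide | C=CC[Mg]Br | starting material
6 | (5S)-5,8-dimethylnona-1,7-dien-4-one | CC(C)=CC[C@H](C)C(=O)CC=C | intermediate
7 | 2-[(2S)-5-methylhex-4-en-2-yl]-2-(prop-2-en-1-yl)-1,3-dioxolane | CC(C)=CC[C@H](C)C1(CC=C)OCCO1 | intermediate
8 | (3S)-3-[2-(prop-2-en-1-yl)-1,3-dioxolan-2-yl]butanal | O=CC[C@H](C)C1(CC=C)OCCO1 | intermediate
9 | (4S)-4-benzyl-1,3-oxazolidin-2-one | O=C1N[C@@H](Cc2ccccc2)CO1 | starting material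
10 | methyl 4-chloro-4-oxobutanoate | COC(=O)CCC(Cl)=O | starting material
11 | methyl 4-[(4S)-4-benzyl-2-oxo-1,3-oxazolidin-3-yl]-4-oxobutanoate | COC(=O)CCC(=O)N1C(=O)OC[C@@H]1Cc1ccccc1 | intermediate
12 | methyl (3S,4R,6S)-3-{[(4S)-4-benzyl-2-oxo-1,3-oxazolidin-3-yl]carbonyl}-4-hydroxy-6-[2-(prop-2-en-1-yl)-1,3-dioxolan-2-yl]heptanoate | COC(=O)C[C@H](C(=O)N1C(=O)OC[C@@H]1Cc1ccccc1)[C@H](O)C[C@H](C)C1(CC=C)OCCO1 | intermediate
13 | (2S)-2-{(1R,3S)-1-hydroxy-3-[2-(prop-2-en-1-yl)-1,3-dioxolan-2-yl]butyl}-4-methoxy-4-oxobutanoic acid | COC(=O)C[C@H](C(O)=O)[C@H](O)C[C@H](C)C1(CC=C)OCCO1 | intermediate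
14 | (2R,3S)-5-oxo-2-{(2S)-2-[2-(prop-2-en-1-yl)-1,3-dioxolan-2-yl]propyl}oxolane-3-carboxylic acid | O=C1C[C@H](C(O)=O)[C@@H](C[C@H](C)C2(CC=C)OCCO2)O1 | intermediate
15 | (2R,3S)-5-oxo-2-{(2S)-2-[2-(prop-2-en-1-yl)-1,3-dioxolan-2-yl]propyl}oxolane-3-carbonyl chloride | O=C1C[C@H](C(Cl)=O)[C@@H](C[C@H](C)C2(CC=C)OCCO2)O1 | intermediate
16 | (2R,3S)-5-oxo-2-{(2S)-2-[2-(prop-2-en-1-yl)-1,3-dioxolan-2-yl]propyl}oxolane-3-carbaldehyde | O=C1C[C@H](C=O)[C@@H](C[C@H](C)C2(CC=C)OCCO2)O1 | intermediate
17 | (2-methylprop-2-en-1-yl)magnesium chloride | C=C(C)C[Mg]Cl | starting material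
18 | (4R,5R)-4-[(1R)-1-hydroxy-3-methylbut-3-en-1-yl]-5-{(2S)-2-[2-(prop-2-en-1-yl)-1,3-dioxolan-2-yl]propyl}oxolan-2-one | O=C1C[C@H]([C@H](O)CC(C)=C)[C@@H](C[C@H](C)C2(CC=C)OCCO2)O1 | intermediate
19 | (4S,5R)-4-[(1R)-1-{[tert-butyl(dimethyl)silyl]oxy}-3-methylbut-3-en-1-yl]-5-{(2S)-2-[2-(prop-2-en-1-yl)-1,3-dioxolan-2-yl]propyl}oxolan-2-one | O=C1C[C@H]([C@H](O[Si](C)(C)C(C)(C)C)CC(C)=C)[C@@H](C[C@H](C)C2(CC=C)OCCO2)O1 | intermediate
20 | {2-[(2S)-1-{(2R,3S)-3-[(1R)-1-{[tert-butyl(dimethyl)silyl]oxy}-3-oxobutyl]-5-oxooxolan-2-yl}propan-2-yl]-1,3-dioxolan-2-yl}acetaldehyde | O=C1C[C@H]([C@H](O[Si](C)(C)C(C)(C)C)CC(C)=O)[C@@H](C[C@H](C)C2(CC=O)OCCO2)O1 | intermediate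
21 | (1S,4S,6R,7S,8R,10R)-8-{[tert-butyl(dimethyl)silyl]oxy}-3,3-(ethane-1,2-diyldioxy)-1,10-dihydroxy-13-norgermacran-12,6-olide | C1C(=O)O[C@@H]2C[C@H](C)C3(OCCO3)C[C@H](O)[C@](C)(O)C[C@@H](O[Si](C)(C)C(C)(C)C)[C@@H]12 | intermediate
22 | (1S,4S,6R,7S,8R,10R)-8-{[tert-butyl(dimethyl)silyl]oxy}-3,3-(ethane-1,2-diyldioxy)-1,10-(propane-2,2-diyldioxy)-13-norgermacran-12,6-olide | C1C(=O)O[C@@H]2C[C@H](C)C3(OCCO3)C[C@@H]4OC(C)(C)O[C@]4(C)C[C@@H](O[Si](C)(C)C(C)(C)C)[C@@H]12 | intermediate
23 | C11-(dimethylaminomethyl) derivative of 22 (C11 configuration left open) | CN(C)CC1C(=O)O[C@@H]2C[C@H](C)C3(OCCO3)C[C@@H]4OC(C)(C)O[C@]4(C)C[C@@H](O[Si](C)(C)C(C)(C)C)[C@@H]12 | intermediate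
24 | N-methyl quaternary ammonium iodide of 23 | C[N+](C)(C)CC1C(=O)O[C@@H]2C[C@H](C)C3(OCCO3)C[C@@H]4OC(C)(C)O[C@]4(C)C[C@@H](O[Si](C)(C)C(C)(C)C)[C@@H]12.[I-] | intermediate
25 | (1S,4S,6R,7S,8R,10R)-8-{[tert-butyl(dimethyl)silyl]oxy}-3,3-(ethane-1,2-diyldioxy)-1,10-(propane-2,2-diyldioxy)germacr-11(13)-en-12,6-olide | C=C1C(=O)O[C@@H]2C[C@H](C)C3(OCCO3)C[C@@H]4OC(C)(C)O[C@]4(C)C[C@@H](O[Si](C)(C)C(C)(C)C)[C@@H]12 | intermediate
26 | (1S,4S,6R,7R,8R,10R)-3,3-(ethane-1,2-diyldioxy)-8-hydroxy-1,10-(propane-2,2-diyldioxy)germacr-11(13)-en-12,6-olide | C=C1C(=O)O[C@@H]2C[C@H](C)C3(OCCO3)C[C@@H]4OC(C)(C)O[C@]4(C)C[C@@H](O)[C@@H]12 | intermediate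
27 | (1S,4S,6R,7S,8R,10R)-3,3-(ethane-1,2-diyldioxy)-8-(2-methylpropanoyloxy)-1,10-(propane-2,2-diyldioxy)germacr-11(13)-en-12,6-olide | C=C1C(=O)O[C@@H]2C[C@H](C)C3(OCCO3)C[C@@H]4OC(C)(C)O[C@]4(C)C[C@@H](OC(=O)C(C)C)[C@@H]12 | intermediate
28 | (1S,4S,6R,7S,8R,10R)-1,10-dihydroxy-8-(2-methylpropanoyloxy)-3-oxogermacr-11(13)-en-12,6-olide | C=C1C(=O)O[C@@H]2C[C@H](C)C(=O)C[C@H](O)[C@](C)(O)C[C@@H](OC(=O)C(C)C)[C@@H]12 | target

**Step count and risks**

Total steps: 19. Longest linear sequence: 18 (steps 1–5 and 7–19; step 6 is a one-step side branch).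

Steps most likely to fail:

Step 13. The ten-membered ring may close too slowly, so that intermolecular coupling or simple reduction of the aldehyde takes over. Closure may also run through a non-chelated or trans-diolate arrangement, or on the other face of the ketone, and give the wrong configuration at C1 or C10. The fallback sets out from diene 19. Ring-closing metathesis of the allyl and methallyl termini (second-generation Hoveyda–Grubbs catalyst, dilute toluene, 80 °C) would give the (Z)-cyclodecene F1. Syn-dihydroxylation (OsO4 cat., N-methylmorpholine N-oxide, acetone/H2O) from the more exposed face would then come back to the route at diol 21. Both hydroxyls arrive suprafacially, so the cis relationship is built in and only the face remains to be steered, if need be with a Sharpless ligand.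

Step 10. The β-acyloxy aldehyde may enolise, with β-elimination of the lactone carboxylate or epimerisation at C7 before addition, or the borane may not fully override the substrate's own facial bias. The fallback sets out from acid chloride 15. Stille acylation with tributyl(2-methylprop-2-en-1-yl)stannane (Pd(PPh3)4 cat., THF, 50 °C) would give the β,γ-unsaturated ketone F2 without passing through the aldehyde. Corey–Bakshi–Shibata reduction ((S)-2-methyl-CBS-oxazaborolidine cat., catecholborane, toluene, −78 °C) would set C8 by catalyst control and come back to the route at alcohol 18.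

Step 4. Traces of acid may move the β,γ-double bond into conjugation with the ketone, or ketalisation of the α-branched ketone may stall, so that the allyl ketal is not formed cleanly. The fallback sets out from Weinreb amide 4 and builds the terminal alkene only after the ketal is in place. Claisen-type acylation of the lithium enolate of ethyl acetate (LiN(i-Pr)2, EtOAc, THF, −78 °C) would give β-keto ester F3. Ketalisation under the same Noyori conditions, now with no alkene next to the ketone, would give dioxolane ester F4. Partial reduction (i-Bu2AlH, toluene, −78 °C) would give dioxolane aldehyde F5. Wittig methylenation (Ph3P=CH2 from Ph3PCH3Br and KOt-Bu, THF, 0 °C) would come back to the route at dioxolane 7.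

Further compounds
F1 | step 13 | (1Z)-cyclodecene from ring-closing metathesis of 19: (4S,6R,7S,8R)-8-{[tert-butyl(dimethyl)silyl]oxy}-3,3-(ethane-1,2-diyldioxy)-13-norgermacr-1(10)-en-12,6-olide | C1C(=O)O[C@@H]2C[C@H](C)C3(OCCO3)C/C=C(/C)C[C@@H](O[Si](C)(C)C(C)(C)C)[C@@H]12
F2 | step 10 | (4S,5R)-4-(3-methylbut-3-enoyl)-5-{(2S)-2-[2-(prop-2-en-1-yl)-1,3-dioxolan-2-yl]propyl}oxolan-2-one | O=C1C[C@H](C(=O)CC(C)=C)[C@@H](C[C@H](C)C2(CC=C)OCCO2)O1
F3 | step 4 | ethyl (4S)-4,7-dimethyl-3-oxooct-6-enoate | CC(C)=CC[C@H](C)C(=O)CC(=O)OCC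
F4 | step 4 | ethyl {2-[(2S)-5-methylhex-4-en-2-yl]-1,3-dioxolan-2-yl}acetate | CC(C)=CC[C@H](C)C1(CC(=O)OCC)OCCO1
F5 | step 4 | {2-[(2S)-5-methylhex-4-en-2-yl]-1,3-dioxolan-2-yl}acetaldehyde | CC(C)=CC[C@H](C)C1(CC=O)OCCO1
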